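Retrosynthesis first removes the O7 sulfate and the ether protecting groups (allyl on O5 and O7, benzyl on O3'), then opens ring C at O1–C8a and at C3–C4.
This leaves ring A as 2-fluoro-4,6-bis(allyloxy)benzoyl chloride and ring B as 3-benzyloxy-4-methoxyacetophenone.
Enabling feature: O1 joins C2 to C8a, and C8a sits on ring A ortho to the C4 carbonyl, so a fluoride on C8a can be displaced by the enolate oxygen on C2 once C-acylation has made C3–C4.
Forward: ring A is dressed by ester formation and double fluoride displacement on 2,4,6-trifluorobenzoyl chloride, and ring B is benzylated. Ring C, the only ring built, closes in the joining step; deallylation, 7-O-sulfation and debenzylation follow.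
Stereochemistry: the target has no stereocentre and no stereogenic double bond, so nothing has to be set.

Key step: step 5

Remark: the aryl sulfate monoesters of the last two steps are drawn as free hydrogen sulfates, as the target is; in practice they would be carried as sodium salts (cation exchange on work-up, which also removes pyridine before the hydrogenolysis), and the free acid released on an acidic ion-exchange resin only if required.

Step 1
Reactants: 1 2,4,6-trifluorobenzoyl chloride
Product: 4 prop-2-enyl 2-fluoro-4,6-bis(prop-2-enyloxy)benzoate, via prop-2-enyl 2,4,6-trifluorobenzoate 2 (not isolated), via prop-2-enyl 2,6-difluoro-4-(prop-2-enyloxy)benzoate 3 (not isolated)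
Conditions: CH2=CHCH2OH (3.1 equiv), NaH (3.05 equiv), THF, 0 °C; add 1, −20 °C; then DMF, −20 °C to rt
Reagents that add atoms: prop-2-en-1-ol (allyl alcohol), C=CCO
Why: NaOCH2CH=CH2 first acylates at the acid chloride, and the allyl ester so formed activates the ring for two nucleophilic aromatic substitutions (SNAr) in which, in dipolar aprotic DMF, the less hindered para fluoride should leave first and one of the two then equivalent ortho fluorides second, the third being switched off by the two new alkoxy donors and by the stoichiometry, while the allyl ester makes any transesterification degenerate.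

Step 2
Reactants: 4 prop-2-enyl 2-fluoro-4,6-bis(prop-2-enyloxy)benzoate
Product: 5 2-fluoro-4,6-bis(prop-2-enyloxy)benzoic acid
Conditions: NaOH, 1,4-dioxane/H2O, 80 °C; then aq. HCl to pH 3, 0 °C
Reagents that add atoms: sodium hydroxide, [Na+].[OH-]
Why: Saponification of the allyl ester (base-mediated acyl substitution) in an alcohol-free medium keeps alkoxide away from the remaining fluoride, and cold, mild acidification should spare the electron-rich acid from protodecarboxylation.

Step 3
Reactants: 5 2-fluoro-4,6-bis(prop-2-enyloxy)benzoic acid
Product: 6 2-fluoro-4,6-bis(prop-2-enyloxy)benzoyl chloride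
Conditions: (COCl)2, DMF (cat.), CH2Cl2, 0 °C to rt
Reagents that add atoms: oxalyl chloride, O=C(Cl)C(=O)Cl
Why: Acid chloride formation through the chloroiminium salt generated from oxalyl chloride and catalytic DMF is standard and leaves the aryl allyl ethers and the aryl fluoride untouched.

Step 4
Reactants: 7 3-hydroxy-4-methoxyacetophenone
Product: 8 1-[3-(benzyloxy)-4-methoxyphenyl]ethanone
Conditions: BnBr, K2CO3, DMF, 60 °C
Reagents that add atoms: benzyl bromide, BrCc1ccccc1
Why: Williamson ether synthesis: the phenoxide formed with K2CO3 displaces bromide from benzyl bromide (SN2), and the methyl ketone does not react under these conditions.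

Step 5
Reactants: 8 1-[3-(benzyloxy)-4-methoxyphenyl]ethanone; 6 2-fluoro-4,6-bis(prop-2-enyloxy)benzoyl chloride
Product: 11 2-[3-(benzyloxy)-4-methoxyphenyl]-5,7-bis(prop-2-enyloxy)chromen-4-one, via lithium enolate 9 (not isolated), via 1,3-diketone 10 (not isolated)
Conditions: LiN(SiMe3)2 (2.2 equiv), THF, −78 °C; 6, −78 °C to rt; then DMF (THF distilled off), K2CO3, 90 °C
Reagents that add atoms: none
Why: LiN(SiMe3)2 turns ketone 8 into lithium enolate 9, which attacks acid chloride 6 at carbon and forms the C3–C4 bond, and the second equivalent of base at once deprotonates the 1,3-diketone 10, so that it rests as its lithium chelate and is not acylated again. After THF is exchanged for DMF, K2CO3 swaps lithium for potassium (Li2CO3 separates), the loosened diketonate turns about C3–C4, its oxygen on C2 adds to the fluorine-bearing C8a to give a Meisenheimer intermediate, and loss of fluoride forms O1–C8a. Ring C thus closes by intramolecular addition–elimination (SNAr), a six-membered closure of 6-exo-trig type through oxygen. The closest known reaction type is the C-aroylation of acetophenone lithium enolates with aroyl chlorides under excess LiN(SiMe3)2, followed by base-mediated cyclisation of 1-(2-fluorophenyl)-1,3-diketones to flavones. No stereocentre is formed. The step needs C- over O-acylation, which the lithium counter-ion in THF and the excess base should secure, and displacement of fluoride alone, which is secured because C8a is ortho to the C4 carbonyl while both allyloxy groups are meta to C8a and cannot donate into the carbon under attack.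

Step 6
Reactants: 11 2-[3-(benzyloxy)-4-methoxyphenyl]-5,7-bis(prop-2-enyloxy)chromen-4-one
Product: 12 2-[3-(benzyloxy)-4-methoxyphenyl]-5,7-dihydroxychromen-4-one
Conditions: Pd(PPh3)4 (5 mol %), morpholine, THF, rt
Reagents that add atoms: none
Why: In this Tsuji–Trost-type deallylation zerovalent palladium ionises each aryl allyl ether to a π-allyl complex of divalent palladium and a phenoxide, morpholine traps the allyl group irreversibly, and the benzyl ether, the methyl ether and the 2-arylpyranone should be left alone.

Step 7
Reactants: 12 2-[3-(benzyloxy)-4-methoxyphenyl]-5,7-dihydroxychromen-4-one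
Product: 13 2-[3-(benzyloxy)-4-methoxyphenyl]-5-hydroxy-4-oxochromen-7-yl hydrogen sulfate
Conditions: SO3·pyridine (1.5 equiv), pyridine, rt
Reagents that add atoms: sulfur trioxide–pyridine complex, O=S(=O)([O-])[n+]1ccccc1
Why: O-Sulfation of a phenol by the SO3·pyridine complex should take place only at the acidic, unhindered 7-hydroxyl, because the 5-hydroxyl is tied up in a hydrogen bond to the C4 carbonyl and O3' is benzylated.

Step 8
Reactants: 13 2-[3-(benzyloxy)-4-methoxyphenyl]-5-hydroxy-4-oxochromen-7-yl hydrogen sulfate
Product: 14 5-hydroxy-2-(3-hydroxy-4-methoxyphenyl)-4-oxochromen-7-yl hydrogen sulfate (luteolin 4'-methyl ether 7-sulfate)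
Conditions: H2 (1 atm), Pd/C, MeOH/H2O, rt
Reagents that add atoms: none
Why: Catalytic hydrogenolysis cleaves the benzylic C–O bond of the aryl benzyl ether, while aryl sulfate salts and the conjugated C2–C3 double bond of a flavone are known to persist at ambient pressure and temperature.

Compound list
1 | 2,4,6-trifluorobenzoyl chloride | O=C(Cl)c1c(F)cc(F)cc1F | starting material
2 | prop-2-enyl 2,4,6-trifluorobenzoate (formed in the flask, not isolated) | C=CCOC(=O)c1c(F)cc(F)cc1F | intermediate
3 | prop-2-enyl 2,6-difluoro-4-(prop-2-enyloxy)benzoate (formed in the flask, not isolated) | C=CCOC(=O)c1c(F)cc(OCC=C)cc1F | intermediate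
4 | prop-2-enyl 2-fluoro-4,6-bis(prop-2-enyloxy)benzoate | C=CCOC(=O)c1c(F)cc(OCC=C)cc1OCC=C | intermediate
5 | 2-fluoro-4,6-bis(prop-2-enyloxy)benzoic acid | OC(=O)c1c(F)cc(OCC=C)cc1OCC=C | intermediate
6 | 2-fluoro-4,6-bis(prop-2-enyloxy)benzoyl chloride | C=CCOc1cc(F)c(C(=O)Cl)c(OCC=C)c1 | intermediate
7 | 3-hydroxy-4-methoxyacetophenone | CC(=O)c1ccc(OC)c(O)c1 | starting material
8 | 1-[3-(benzyloxy)-4-methoxyphenyl]ethanone | CC(=O)c1ccc(OC)c(OCc2ccccc2)c1 | intermediate
9 | lithium 1-[3-(benzyloxy)-4-methoxyphenyl]ethenolate, the lithium enolate of 8 (formed in the flask, not isolated) | [Li+].C=C([O-])c1ccc(OC)c(OCc2ccccc2)c1 | intermediate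
10 | 1-[3-(benzyloxy)-4-methoxyphenyl]-3-[2-fluoro-4,6-bis(prop-2-enyloxy)phenyl]propane-1,3-dione (held in the flask as its lithium, then potassium, enolate; not isolated) | C=CCOc1cc(F)c(C(=O)CC(=O)c2ccc(OC)c(OCc3ccccc3)c2)c(OCC=C)c1 | intermediate
11 | 2-[3-(benzyloxy)-4-methoxyphenyl]-5,7-bis(prop-2-enyloxy)chromen-4-one | C=CCOc1cc(OCC=C)c2c(c1)oc(-c1ccc(OC)c(OCc3ccccc3)c1)cc2=O | intermediate
12 | 2-[3-(benzyloxy)-4-methoxyphenyl]-5,7-dihydroxychromen-4-one | COc1ccc(-c2cc(=O)c3c(O)cc(O)cc3o2)cc1OCc1ccccc1 | intermediate
13 | 2-[3-(benzyloxy)-4-methoxyphenyl]-5-hydroxy-4-oxochromen-7-yl hydrogen sulfate | COc1ccc(-c2cc(=O)c3c(O)cc(OS(=O)(=O)O)cc3o2)cc1OCc1ccccc1 | intermediate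
14 | 5-hydroxy-2-(3-hydroxy-4-methoxyphenyl)-4-oxochromen-7-yl hydrogen sulfate (luteolin 4'-methyl ether 7-sulfate) | COc1ccc(-c2cc(=O)c3c(O)cc(OS(=O)(=O)O)cc3o2)cc1O | target

Total step count: 8. Longest linear sequence: 7 steps (steps 1, 2, 3, 5, 6, 7 and 8); the ketone branch contributes step 4.

Steps most likely to fail

Step 5. The enolate may be acylated at oxygen, or the amide base may attack the hindered, electron-rich acid chloride, so that little diketone reaches the ring closure; the fluoride displacement on the donor-substituted ring may also be slow in the one-pot mixture. The fallback sets out from acid 5. Benzotriazole and SOCl2 in CH2Cl2 convert it into the N-acylbenzotriazole (1H-benzotriazol-1-yl)[2-fluoro-4,6-bis(prop-2-enyloxy)phenyl]methanone F1, a neutral acyl donor of a class known to acylate ketone lithium enolates at carbon. F1 is added to enolate 9 (from 8 and LiN(SiMe3)2, THF, −78 °C to rt), which should give diketone 10; this is now isolated and cyclised in a separate operation with Cs2CO3 in DMF at 80 °C. The fallback comes back to the route at flavone 11.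

Step 1. Alkoxide may attack the second ortho position before the para fluoride has reacted, or a third displacement may set in, so that regioisomeric or over-substituted esters accompany 4. The fallback replaces nucleophilic substitution by an electrophilic formylation and does not branch from a numbered compound: it sets out from commercial 5-fluorobenzene-1,3-diol (Oc1cc(O)cc(F)c1) in place of 1. Double Williamson allylation (allyl bromide, K2CO3, acetone, reflux) should give 1-fluoro-3,5-bis(prop-2-enyloxy)benzene F2. Vilsmeier–Haack formylation (POCl3, DMF, 0 °C to 60 °C) is expected para to one ether oxygen and ortho to the other, since the position flanked by both alkoxy groups is more hindered; this gives 2-fluoro-4,6-bis(prop-2-enyloxy)benzaldehyde F3. Pinnick oxidation (NaClO2, NaH2PO4, 2-methylbut-2-ene, t-BuOH/H2O) then delivers the acid. The fallback comes back to the route at acid 5, so that steps 1 and 2 both drop out.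

Step 8. The hydrogenolysis may stall through poisoning of the catalyst by the sulfate salt or by traces of pyridine, and forcing it may reduce the C2–C3 double bond or cost the sulfate. The fallback sets out from 12 and avoids hydrogen altogether. 2,2,2-Trichloroethyl chlorosulfate (ClS(=O)(=O)OCC(Cl)(Cl)Cl) with Et3N and DMAP (cat.) in THF should give the neutral, chromatographable sulfate diester 2-[3-(benzyloxy)-4-methoxyphenyl]-5-hydroxy-4-oxochromen-7-yl 2,2,2-trichloroethyl sulfate F4. BCl3 with pentamethylbenzene in CH2Cl2 at −78 °C then removes the benzyl group as a cation, giving 5-hydroxy-2-(3-hydroxy-4-methoxyphenyl)-4-oxochromen-7-yl 2,2,2-trichloroethyl sulfate F5. Zn dust with HCO2NH4 in MeOH at rt finally cleaves the trichloroethyl group by reductive fragmentation. The fallback comes back to the route at target 14.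

Further compounds
F1 | step 5 | (1H-benzotriazol-1-yl)[2-fluoro-4,6-bis(prop-2-enyloxy)phenyl]methanone | C=CCOc1cc(F)c(C(=O)n2nnc3ccccc32)c(OCC=C)c1
F2 | step 1 | 1-fluoro-3,5-bis(prop-2-enyloxy)benzene | C=CCOc1cc(F)cc(OCC=C)c1
F3 | step 1 | 2-fluoro-4,6-bis(prop-2-enyloxy)benzaldehyde | C=CCOc1cc(F)c(C=O)c(OCC=C)c1
F4 | step 8 | 2-[3-(benzyloxy)-4-methoxyphenyl]-5-hydroxy-4-oxochromen-7-yl 2,2,2-trichloroethyl sulfate | COc1ccc(-c2cc(=O)c3c(O)cc(OS(=O)(=O)OCC(Cl)(Cl)Cl)cc3o2)cc1OCc1ccccc1
F5 | step 8 | 5-hydroxy-2-(3-hydroxy-4-methoxyphenyl)-4-oxochromen-7-yl 2,2,2-trichloroethyl sulfate | COc1ccc(-c2cc(=O)c3c(O)cc(OS(=O)(=O)OCC(Cl)(Cl)Cl)cc3o2)cc1O
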